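The target is cut at the O–C1 bond of its ring oxirane (C1–C6), which sits on the face of the cyclohexene ring that also carries O-2 and O-3 (the α face) and is thus out of reach of a sterically ruled epoxidation. The oxygen is relayed instead: in a Payne rearrangement an α-alkoxide on C6 opens an exocyclic C1–C7 spiro-oxirane, made from the free β face, at the quaternary carbon C1. One operation forms O–C1, closes the ring oxirane, inverts C1 and frees O-7. The precursor is a 4-bromocyclohexene bearing the spiro-oxirane, a 6α-acetate, and O-2 and O-3 as two different ethers (silyl, PMB), so that the endgame needs no acid.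

Key step: step 9

Conventions: every intermediate is numbered as the target. C1 becomes the quaternary oxirane carbon, C2 and C3 carry the oxygens of the starting diol, C4 carries bromine, C4=C5 is the ring alkene, C6 becomes the oxirane CH, and C7 is the exocyclic carbon. α is the ring face of O-2 and O-3, β the opposite face. PMB = 4-methoxybenzyl, TBS = tert-butyldimethylsilyl, Bz = benzoyl.

Step 1
Reactants: 1 (1S,2S)-3-bromocyclohexa-3,5-diene-1,2-diol; 2 4-methoxybenzaldehyde dimethyl acetal
Product: 3 cis-fused 4-methoxybenzylidene acetal of 1 across O-2/O-3 (either epimer at the acetal carbon)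
Conditions: 2 (1.2 equiv), camphorsulfonic acid (cat.), CH2Cl2, −20 °C
Reagents that add atoms: 2, 4-methoxybenzaldehyde dimethyl acetal, COc1ccc(cc1)C(OC)OC
Why: Acid-catalysed transacetalisation of a cis-1,2-diol closes the cis-fused dioxolane at low temperature before the acid-labile diene can aromatise; the new acetal carbon may form as either epimer, which is of no consequence because it becomes a CH2 group in step 2.

Step 2
Reactants: 3 4-methoxybenzylidene acetal
Product: 4 3α-O-PMB ether with free 2α-hydroxyl, (1S,6S)-5-bromo-6-[(4-methoxybenzyl)oxy]cyclohexa-2,4-dien-1-ol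
Conditions: i-Bu2AlH, CH2Cl2, −78 → 0 °C; aq. KNaC4H4O6
Reagents that add atoms: none
Why: Reductive acetal cleavage should be regioselective because i-Bu2AlH binds the less hindered and more electron-rich O-2, remote from the vinyl bromide, so that this C–O bond ionises and hydride reduces the oxocarbenium ion left on O-3; no ring stereocentre is touched.

Step 3
Reactants: 4 3α-O-PMB ether with free 2α-hydroxyl; 5 tert-butyldimethylsilyl chloride
Product: 6 2α-O-TBS 3α-O-PMB diene (4-bromo; alkenes C4=C5 and C6=C1)
Conditions: TBSCl, imidazole, DMF, 0 °C → rt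
Reagents that add atoms: 5, tert-butyldimethylsilyl chloride, CC(C)(C)[Si](C)(C)Cl
Why: Imidazole-promoted silyl ether formation on an unhindered secondary allylic alcohol is routine, and silyl migration is excluded because O-3 is already an ether.

Step 4
Reactants: 6 2α-O-TBS 3α-O-PMB diene
Product: 7 1β,6β-diol (4-bromo-2α-OTBS-3α-OPMB-cyclohex-4-ene-1β,6β-diol)
Conditions: OsO4 (cat.), N-methylmorpholine N-oxide, acetone/H2O, 0 °C → rt
Reagents that add atoms: OsO4, O=[Os](=O)(=O)=O; N-methylmorpholine N-oxide, C[N+]1([O-])CCOCC1; water, O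
Why: In this Upjohn dihydroxylation OsO4 should attack only the electron-richer, bromine-free C6=C1 alkene and add suprafacially to the β face, anti to the allylic silyloxy group on C2 and the ether on C3, which sets C1 and C6 as β-hydroxyl centres.

Step 5
Reactants: 7 1β,6β-diol; 8 acetic acid
Product: 9 6α-acetate 1β-alcohol (C6 inverted)
Conditions: PPh3, diisopropyl azodicarboxylate, AcOH, THF, 0 °C → rt
Reagents that add atoms: 8, acetic acid, CC(=O)O
Why: In this Mitsunobu reaction the allylic C6 hydroxyl, not the C1 hydroxyl crowded by the neighbouring OTBS group, should be activated as the alkoxyphosphonium ion and displaced by acetate with SN2 inversion, which places O-6 on the α face; SN2′ attack is disfavoured because it would have to occur at the bromine-bearing C4.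

Step 6
Reactants: 9 6α-acetate 1β-alcohol
Product: 10 1-ketone (6α-acetoxy-4-bromo-2α-OTBS-3α-OPMB-cyclohex-4-en-1-one)
Conditions: Dess–Martin periodinane, pyridine, CH2Cl2, 0 °C; crude ketone used at once
Reagents that add atoms: none
Why: Dess–Martin oxidation of the one remaining secondary alcohol is fast and, with pyridine as buffer, neutral, so the α-acetoxy β,γ-unsaturated ketone should form without epimerisation at C6 or C2; no stereocentre is created.

Step 7
Reactants: 10 1-ketone; 11 Tebbe reagent Cp2Ti(μ-Cl)(μ-CH2)AlMe2
Product: 12 1-methylene compound (C1=C7; 6α-OAc; 2α-OTBS; 3α-OPMB; 4-Br)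
Conditions: Cp2Ti(μ-Cl)(μ-CH2)AlMe2, pyridine (cat.), THF/toluene, −40 → 0 °C
Reagents that add atoms: 11, Cp2Ti(μ-Cl)(μ-CH2)AlMe2 (Tebbe reagent), C[Al-]1(C)C[Ti](C2C=CC=C2)(C2C=CC=C2)[Cl+]1
Why: Tebbe methylenation uses a non-basic titanium methylidene that adds to a ketone far faster than to an ester at low temperature, so the enolisable ketone should give the exocyclic alkene without the epimerisation, β-elimination or acetyl loss that a basic phosphorus ylide would invite; no stereocentre is created.

Step 8
Reactants: 12 1-methylene compound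
Product: 13 spiro-oxirane acetate (C1–C7 oxirane with its oxygen β and C7 α; 6α-OAc; 2α-OTBS; 3α-OPMB; 4-Br)
Conditions: mCPBA, NaHCO3, CH2Cl2, 0 °C → rt
Reagents that add atoms: mCPBA, OOC(=O)c1cccc(Cl)c1
Why: In this Prilezhaev epoxidation the peracid should reach the exocyclic 1,1-disubstituted alkene only from the β face, because O-2, O-3 and O-6 all shield the α face and neither an acetate nor a silyl ether directs a peracid, while the bromine-bearing ring alkene is too electron-poor to react; this sets C1 with the oxirane oxygen β.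

Step 9
Reactants: 13 spiro-oxirane acetate
Product: 15 hydroxymethyl ring oxirane (1α:6α-epoxide; CH2OH β on C1; 2α-OTBS; 3α-OPMB; 4-Br), via 6α-hydroxy spiro-oxirane 14 (not isolated)
Conditions: K2CO3 (0.2 equiv), MeOH, 0 °C
Reagents that add atoms: none
Why: This is a Payne rearrangement, the base-induced isomerisation of an epoxy alcohol: methoxide removes the acetyl group and the C6 alkoxide so freed attacks C1 of the spiro-oxirane from the α face, anti to its C1–O bond, in an intramolecular SN2 displacement that releases the C7 alkoxide. The new ring oxirane closes in the 3-exo-tet mode. C1 is the only centre changed and is inverted stereospecifically, so its configuration follows from the β-oxirane oxygen set in step 8 and the α-oxygen on C6 set in step 5, while C6 keeps its C–O bond. The step needs the equilibrium on the product side and the alkoxide to outrun methoxide: a trisubstituted ring oxirane with a primary alcohol should be favoured over a 1,1-disubstituted oxirane with a secondary alcohol, and C7 is a neopentyl-type carbon that resists intermolecular opening. O-2 and O-3 cannot compete for C1 because they are held as TBS and PMB ethers, both inert to K2CO3 in MeOH.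

Step 10
Reactants: 15 hydroxymethyl ring oxirane
Product: 16 7,2-diol (1α:6α-epoxide; free C7–OH and 2α-OH; 3α-OPMB; 4-Br)
Conditions: Bu4NF, AcOH (1:1), THF, rt
Reagents that add atoms: none
Why: Fluoride-mediated desilylation is buffered with acetic acid so that no alkoxide is present to carry the oxirane back through the spiro isomer towards the freed O-2; no stereocentre is touched.

Step 11
Reactants: 16 7,2-diol; 17 benzoyl chloride
Product: 19 7,2-di-O-benzoate (3α-OPMB; 4-Br), via 7-monobenzoate 18 (not isolated)
Conditions: BzCl (3 equiv), pyridine, DMAP (cat.), CH2Cl2, 0 °C → rt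
Reagents that add atoms: 17, benzoyl chloride, ClC(=O)c1ccccc1
Why: DMAP-catalysed acylation should benzoylate the primary O-7 first and the hindered secondary O-2 next, and since O-3 is still masked the ester pattern of the target is fixed by the protecting groups and not by a choice between two free hydroxyls.

Step 12
Reactants: 19 7,2-di-O-benzoate
Product: 20 4-bromo derivative of the target (7,2-di-O-benzoate with free 3α-OH)
Conditions: DDQ, CH2Cl2/pH 7 phosphate buffer, 0 °C → rt
Reagents that add atoms: none
Why: Oxidative PMB ether cleavage (hydride abstraction by DDQ, then hydrolysis of the oxocarbenium ion) is a neutral process that should spare the allylic oxirane and give no alkoxide that could draw the benzoyl group from O-2 to O-3.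

Step 13
Reactants: 20 4-bromo derivative of the target
Product: 21 target, [(1S,2R,3R,6S)-2-(benzoyloxy)-3-hydroxy-7-oxabicyclo[4.1.0]hept-4-en-1-yl]methyl benzoate (ring atoms numbered as in the route)
Conditions: Bu3SnH, AIBN (cat.), benzene, 80 °C
Reagents that add atoms: none
Why: In this radical-chain tin hydride reduction the stannyl radical should abstract the vinylic bromine, and the sp2 σ-radical on C4, which is not conjugated with the oxirane, should take hydrogen from Bu3SnH with the alkene left in place; no stereocentre is touched.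

Compound list
1 | (1S,2S)-3-bromocyclohexa-3,5-diene-1,2-diol (cis-diol; route numbering: 2α,3α-diol, Br on C4) | BrC1=CC=C[C@H](O)[C@@H]1O | starting material
2 | 4-methoxybenzaldehyde dimethyl acetal | COc1ccc(cc1)C(OC)OC | starting material
3 | (3aS,7aS)-4-bromo-2-(4-methoxyphenyl)-3a,7a-dihydro-1,3-benzodioxole (cis-fused O-2/O-3 acetal, either epimer at the acetal carbon) | COc1ccc(cc1)C1O[C@H]2C=CC=C(Br)[C@H]2O1 | intermediate
4 | (1S,6S)-5-bromo-6-[(4-methoxybenzyl)oxy]cyclohexa-2,4-dien-1-ol (3α-O-PMB, free 2α-OH) | BrC1=CC=C[C@H](O)[C@@H]1OCc1ccc(OC)cc1 | intermediate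
5 | tert-butyldimethylsilyl chloride | CC(C)(C)[Si](C)(C)Cl | starting material
6 | 2α-O-TBS 3α-O-PMB ether of 1 | BrC1=CC=C[C@H](O[Si](C)(C)C(C)(C)C)[C@@H]1OCc1ccc(OC)cc1 | intermediate
7 | 4-bromo-2α-OTBS-3α-OPMB-cyclohex-4-ene-1β,6β-diol | O[C@@H]1C=C(Br)[C@@H](OCc2ccc(OC)cc2)[C@@H](O[Si](C)(C)C(C)(C)C)[C@@H]1O | intermediate
8 | acetic acid | CC(=O)O | starting material
9 | 6α-acetate 1β-alcohol (4-Br, 2α-OTBS, 3α-OPMB) | CC(=O)O[C@H]1C=C(Br)[C@@H](OCc2ccc(OC)cc2)[C@@H](O[Si](C)(C)C(C)(C)C)[C@@H]1O | intermediate
10 | 6α-acetoxy-4-bromo-2α-OTBS-3α-OPMB-cyclohex-4-en-1-one | CC(=O)O[C@H]1C=C(Br)[C@@H](OCc2ccc(OC)cc2)[C@@H](O[Si](C)(C)C(C)(C)C)C1=O | intermediate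
11 | Tebbe reagent, Cp2Ti(μ-Cl)(μ-CH2)AlMe2 | C[Al-]1(C)C[Ti](C2C=CC=C2)(C2C=CC=C2)[Cl+]1 | starting material
12 | 1-methylene compound (C1=C7; 6α-OAc, 4-Br, 2α-OTBS, 3α-OPMB) | CC(=O)O[C@H]1C=C(Br)[C@@H](OCc2ccc(OC)cc2)[C@@H](O[Si](C)(C)C(C)(C)C)C1=C | intermediate
13 | spiro-oxirane acetate (C1–C7 oxirane, oxygen β, C7 α; 6α-OAc, 4-Br, 2α-OTBS, 3α-OPMB) | CC(=O)O[C@H]1C=C(Br)[C@@H](OCc2ccc(OC)cc2)[C@@H](O[Si](C)(C)C(C)(C)C)[C@@]13CO3 | intermediate
14 | 6α-hydroxy spiro-oxirane (13 without the acetyl group) | O[C@H]1C=C(Br)[C@@H](OCc2ccc(OC)cc2)[C@@H](O[Si](C)(C)C(C)(C)C)[C@@]13CO3 | intermediate (not isolated)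
15 | hydroxymethyl ring oxirane (1α,6α-epoxide, CH2OH β on C1; 4-Br, 2α-OTBS, 3α-OPMB) | OC[C@]12O[C@H]1C=C(Br)[C@@H](OCc3ccc(OC)cc3)[C@H]2O[Si](C)(C)C(C)(C)C | intermediate
16 | 7,2-diol (1α,6α-epoxide; 4-Br, 3α-OPMB) | OC[C@]12O[C@H]1C=C(Br)[C@@H](OCc3ccc(OC)cc3)[C@H]2O | intermediate
17 | benzoyl chloride | ClC(=O)c1ccccc1 | starting material
18 | 7-O-benzoate of 16 (free 2α-OH) | O=C(OC[C@]12O[C@H]1C=C(Br)[C@@H](OCc3ccc(OC)cc3)[C@H]2O)c1ccccc1 | intermediate (not isolated)
19 | 7,2-di-O-benzoate of 16 (3α-OPMB, 4-Br) | O=C(OC[C@]12O[C@H]1C=C(Br)[C@@H](OCc3ccc(OC)cc3)[C@H]2OC(=O)c2ccccc2)c1ccccc1 | intermediate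
20 | 4-bromo derivative of the target (free 3α-OH) | O=C(OC[C@]12O[C@H]1C=C(Br)[C@@H](O)[C@H]2OC(=O)c2ccccc2)c1ccccc1 | intermediate
21 | [(1S,2R,3R,6S)-2-(benzoyloxy)-3-hydroxy-7-oxabicyclo[4.1.0]hept-4-en-1-yl]methyl benzoate (ring atoms numbered as in the route) | O=C(OC[C@]12O[C@H]1C=C[C@@H](O)[C@H]2OC(=O)c1ccccc1)c1ccccc1 | target

Total step count: 13. Longest linear sequence: 13 steps (1 to 21; the route is linear).

Steps most likely to fail

Step 9 (Payne rearrangement). Methoxide may open the spiro-oxirane at C7 instead of the intramolecular attack, the migration may stop at an unfavourable equilibrium, or the silyl group may wander from O-2 to the new alkoxides and let O-2 attack C1. In the fallback the α-oxirane is delivered by a hydroxyl instead of being relayed. It sets out from 12: K2CO3 in MeOH should remove the acetate to give the bis-allylic 6α-alcohol F1. Catalytic Ph3SiOReO3 in Et2O at −40 °C should then move the hydroxyl to the unhindered terminus C7 by 1,3-transposition, with conjugation as the driving force, giving the 7-hydroxy-1(6),4-diene F2. Bu4NF/AcOH should free O-2 to give the diene diol F3. VO(acac)2/t-BuOOH should finally epoxidise C1=C6 syn to the ring hydroxyl on C2 (hydroxyl-directed epoxidation of a cyclohexenol), which comes back to the route at diol 16.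

Step 7 (methylenation). Ketone 10 may enolise towards C6 (epimerisation, migration of the ring alkene into conjugation) or expel the C3 ether by β-elimination before it is trapped; the titanium reagent may also attack the acetate, and its aluminium component may ionise the bis-allylic acetate of the product. The fallback is a two-stage Peterson olefination. From 10, Me3SiCH2Li/CeCl3 in THF at −78 °C should add to the carbonyl from the β face without enolisation to give the tertiary β-hydroxysilane F4, and BF3·OEt2 at −40 °C should bring about the acid-type Peterson elimination, which comes back to the route at alkene 12.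

Step 13 (debromination). The stannyl radical may add to C4=C5 of the product, after which the radical on C5 would open the neighbouring oxirane, or the benzoyl group may drift from O-2 to the free O-3 at 80 °C. In the fallback bromine is removed before the allylic oxirane exists, once it has done its work in steps 4 and 8. From 13, Bu3SnH/AIBN should give the bromine-free spiro-oxirane acetate F5. The conditions of step 9 should convert it into the bromine-free hydroxymethyl ring oxirane F6, those of step 10 into the bromine-free 7,2-diol F7, and those of step 11 into the bromine-free dibenzoate PMB ether F8. DDQ as in step 12 then comes back to the route at the target 21.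

Further compounds
F1 | step 9 | 6α-hydroxy-1-methylene compound (12 without the acetyl group) | O[C@H]1C=C(Br)[C@@H](OCc2ccc(OC)cc2)[C@@H](O[Si](C)(C)C(C)(C)C)C1=C
F2 | step 9 | 7-hydroxy-1(6),4-diene (4-Br, 2α-OTBS, 3α-OPMB) | OCC1=CC=C(Br)[C@@H](OCc2ccc(OC)cc2)[C@H]1O[Si](C)(C)C(C)(C)C
F3 | step 9 | 7,2α-dihydroxy-1(6),4-diene (4-Br, 3α-OPMB) | OCC1=CC=C(Br)[C@@H](OCc2ccc(OC)cc2)[C@H]1O
F4 | step 7 | 1α-hydroxy-1β-(trimethylsilylmethyl) adduct of 10 | CC(=O)O[C@H]1C=C(Br)[C@@H](OCc2ccc(OC)cc2)[C@@H](O[Si](C)(C)C(C)(C)C)[C@]1(O)C[Si](C)(C)C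
F5 | step 13 | bromine-free analogue of 13 | CC(=O)O[C@H]1C=C[C@@H](OCc2ccc(OC)cc2)[C@@H](O[Si](C)(C)C(C)(C)C)[C@@]13CO3
F6 | step 13 | bromine-free analogue of 15 | OC[C@]12O[C@H]1C=C[C@@H](OCc3ccc(OC)cc3)[C@H]2O[Si](C)(C)C(C)(C)C
F7 | step 13 | bromine-free analogue of 16 | OC[C@]12O[C@H]1C=C[C@@H](OCc3ccc(OC)cc3)[C@H]2O
F8 | step 13 | bromine-free analogue of 19 | O=C(OC[C@]12O[C@H]1C=C[C@@H](OCc3ccc(OC)cc3)[C@H]2OC(=O)c2ccccc2)c1ccccc1
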